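**Strategy**

Everything rests on breaking the O1–C2 bond of the chroman. C2 is at once the tertiary aryl-ether carbon of the pyran ring and the allylic end of the C1′=C2′–C3′=C4′ diene, i.e. one terminus of the pentadienyl unit C2–C1′–C2′–C3′–C4′. A racemic bis-allylic C2′ methyl carbonate that carries a free ortho-phenol and two preformed E trisubstituted alkenes is ionised by Pd(0) with a chiral diphosphine; the phenol oxygen closes the pyran ring at C2, which sets the only stereocentre and delivers the (1′E,3′E)-diene in one operation. The precursor comes from a Nozaki–Hiyama–Kishi union of an aryl-side E-enal with an ionone-derived E-alkenyl iodide; ester hydrolysis then gives the acid.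

Key step: step 10

Remark on the chemistry: chroman atoms are numbered O1, C2, C3, C4, C4a–C8a and the side chain C1′–C6′ outward from C2. The target is (R) at C2 with (1′E,3′E) geometry, and the cyclisation precursor 15 is the (3E,6E) isomer. Assumption: the (R,R)-ligand is taken to give the 2R series by analogy with the closure of E allylic carbonates to 2-methyl-2-vinylchromans; if the sense proves opposite, the (S,S)-ligand is used.

**Route**

Step 1
Reactants: 1 methyl 4-hydroxy-3-iodobenzoate
Product: 2 methyl 4-[(tert-butyldimethylsilyl)oxy]-3-iodobenzoate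
Conditions: TBSCl (1.2 equiv), imidazole (2.5 equiv), DMF, rt
Reagents that add atoms: tert-butyldimethylsilyl chloride, CC(C)(C)[Si](C)(C)Cl
Why: Imidazole-promoted silyl ether formation on the acidic phenol masks it, so that the ortho alkyne of step 2 cannot close to a benzofuran and the organochromium reagent of step 7 is not protonated.

Step 2
Reactants: 2 methyl 4-[(tert-butyldimethylsilyl)oxy]-3-iodobenzoate; 3 (2E)-3-methylpent-2-en-4-yn-1-ol
Product: 4 methyl 4-[(tert-butyldimethylsilyl)oxy]-3-[(3E)-5-hydroxy-3-methylpent-3-en-1-yn-1-yl]benzoate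
Conditions: PdCl2(PPh3)2 (2 mol%), CuI (4 mol%), Et3N, THF, rt
Reagents that add atoms: none
Why: Sonogashira coupling of an aryl iodide with a terminal enyne runs at room temperature, tolerates the free allylic alcohol, the ester and the silyl ether, and brings in the E trisubstituted alkene ready-made from commercial 3, so no unselective olefination is needed.

Step 3
Reactants: 4 methyl 4-[(tert-butyldimethylsilyl)oxy]-3-[(3E)-5-hydroxy-3-methylpent-3-en-1-yn-1-yl]benzoate
Product: 6 methyl 4-[(tert-butyldimethylsilyl)oxy]-3-[(3E)-5-hydroxy-3-methylpent-3-en-1-yl]benzoate, via cis-styrenyl dienol 5 (not isolated)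
Conditions: 2-nitrobenzenesulfonylhydrazide (NBSH, 3 × 3 equiv), Et3N, THF, rt
Reagents that add atoms: none
Why: Diimide reduction transfers H2 syn to the alkyne and then to the resulting cis-disubstituted styrenyl alkene, whereas the trisubstituted allylic alkene should react far more slowly, so its E geometry, the ester and the silyl ether should survive.

Step 4
Reactants: 6 methyl 4-[(tert-butyldimethylsilyl)oxy]-3-[(3E)-5-hydroxy-3-methylpent-3-en-1-yl]benzoate
Product: 7 methyl 4-[(tert-butyldimethylsilyl)oxy]-3-[(3E)-3-methyl-5-oxopent-3-en-1-yl]benzoate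
Conditions: TEMPO (10 mol%), PhI(OAc)2 (1.1 equiv), CH2Cl2, rt
Reagents that add atoms: none
Why: Oxoammonium (TEMPO/PhI(OAc)2) oxidation of a primary allylic alcohol stops at the aldehyde under nearly neutral conditions that should not isomerise the E enal, as in the geraniol-to-geranial case.

Step 5
Reactants: 8 dihydro-β-ionone [4-(2,6,6-trimethylcyclohex-1-en-1-yl)butan-2-one]
Product: 10 2-(but-3-yn-1-yl)-1,3,3-trimethylcyclohex-1-ene, via enol phosphate 9 (not isolated)
Conditions: LDA (1.1 equiv), THF, −78 °C; ClP(O)(OEt)2, −78 °C → rt; LDA (2.3 equiv), −78 °C → rt; H2O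
Reagents that add atoms: none
Why: Negishi's methyl ketone-to-alkyne protocol relies on kinetic deprotonation at the methyl group, O-phosphorylation and LDA-induced β-elimination of the enol phosphate, and the tetrasubstituted ring alkene is inert to all of it.

Step 6
Reactants: 10 2-(but-3-yn-1-yl)-1,3,3-trimethylcyclohex-1-ene
Product: 12 2-[(3E)-4-iodo-3-methylbut-3-en-1-yl]-1,3,3-trimethylcyclohex-1-ene, via alkenylalane 11 (not isolated)
Conditions: Me3Al (2.5 equiv), Cp2ZrCl2 (25 mol%), CH2Cl2, 0 °C → rt; I2 (1.2 equiv), THF, −30 → 0 °C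
Reagents that add atoms: trimethylaluminium, C[Al](C)C; iodine, II
Why: Zirconium-catalysed carboalumination (Negishi) adds methyl and aluminium syn with methyl at the internal carbon, and iodinolysis of the C–Al bond with retention fixes the E alkenyl iodide.

Step 7
Reactants: 7 methyl 4-[(tert-butyldimethylsilyl)oxy]-3-[(3E)-3-methyl-5-oxopent-3-en-1-yl]benzoate; 12 2-[(3E)-4-iodo-3-methylbut-3-en-1-yl]-1,3,3-trimethylcyclohex-1-ene
Product: 13 methyl 4-[(tert-butyldimethylsilyl)oxy]-3-[(3E,6E)-5-hydroxy-3,7-dimethyl-9-(2,6,6-trimethylcyclohex-1-en-1-yl)nona-3,6-dien-1-yl]benzoate (racemic at C5)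
Conditions: CrCl2 (4 equiv), NiCl2 (2 mol%), DMSO/THF, rt; pH 7 aqueous work-up, Et3N-deactivated silica
Reagents that add atoms: none
Why: In the Nozaki–Hiyama–Kishi coupling the nickel-generated alkenylchromium(III) reagent adds 1,2 to the enal with retention of both alkene geometries and leaves the ester and silyl ether alone; the new carbinol centre forms as a racemate, which is what step 10 is designed to accept.

Step 8
Reactants: 13 methyl 4-[(tert-butyldimethylsilyl)oxy]-3-[(3E,6E)-5-hydroxy-3,7-dimethyl-9-(2,6,6-trimethylcyclohex-1-en-1-yl)nona-3,6-dien-1-yl]benzoate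
Product: 14 methyl 4-[(tert-butyldimethylsilyl)oxy]-3-[(3E,6E)-5-[(methoxycarbonyl)oxy]-3,7-dimethyl-9-(2,6,6-trimethylcyclohex-1-en-1-yl)nona-3,6-dien-1-yl]benzoate (racemic)
Conditions: ClCO2Me (3 equiv), pyridine (6 equiv), DMAP (10 mol%), CH2Cl2, 0 °C; Et3N-deactivated silica
Reagents that add atoms: methyl chloroformate, COC(=O)Cl
Why: Carbonate formation (O-acylation with a chloroformate) can only occur at the one free hydroxyl because the phenol is silylated, and the pyridine buffer avoids acid ionisation of the bis-allylic system.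

Step 9
Reactants: 14 methyl 4-[(tert-butyldimethylsilyl)oxy]-3-[(3E,6E)-5-[(methoxycarbonyl)oxy]-3,7-dimethyl-9-(2,6,6-trimethylcyclohex-1-en-1-yl)nona-3,6-dien-1-yl]benzoate
Product: 15 methyl 4-hydroxy-3-[(3E,6E)-5-[(methoxycarbonyl)oxy]-3,7-dimethyl-9-(2,6,6-trimethylcyclohex-1-en-1-yl)nona-3,6-dien-1-yl]benzoate (racemic; used promptly)
Conditions: TBAF (1.1 equiv), AcOH (1.2 equiv), THF, 0 °C
Reagents that add atoms: none
Why: Fluoride-mediated silyl ether cleavage is fast for an aryl silyl ether activated by the para ester, and the acetic acid buffer keeps the phenol protonated so that it should neither attack the carbonate nor cyclise without the catalyst.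

Step 10
Reactants: 15 methyl 4-hydroxy-3-[(3E,6E)-5-[(methoxycarbonyl)oxy]-3,7-dimethyl-9-(2,6,6-trimethylcyclohex-1-en-1-yl)nona-3,6-dien-1-yl]benzoate
Product: 16 methyl (2R)-2-methyl-2-[(1E,3E)-4-methyl-6-(2,6,6-trimethylcyclohex-1-en-1-yl)hexa-1,3-dien-1-yl]chromane-6-carboxylate
Conditions: Pd2(dba)3·CHCl3 (5 mol%), (R,R)-DACH-phenyl Trost ligand (15 mol%), AcOH (1 equiv), CH2Cl2 (0.05 M), rt
Reagents that add atoms: none
Why: Proposed new method: Pd(0) ionises the carbonate anti to the leaving group (CO2 and methoxide are lost) to a W-shaped η3-pentadienyl palladium cation, bound over C2–C1′–C2′ with the C3′=C4′ alkene as a syn substituent, and the phenol oxygen, acidified by the para ester, attacks C2 anti to palladium. The closest known reaction is the Pd/Trost-ligand asymmetric allylic etherification (Tsuji–Trost type) that closes phenols onto E trisubstituted primary allylic carbonates to give 2-methyl-2-vinylchromans; new here are the secondary bis-allylic leaving group and the pentadienyl cation. The pyran ring closes 6-exo at the tertiary terminus because attack at C2′ or C4′ would need an eight- or ten-membered ring, and the syn,syn allyl (an anti dienyl arm would clash with the anti substituent on C2) makes C1′=C2′ E while C3′=C4′, which never passes through a σ-palladium at C4′, stays E. The C2 stereocentre is set by the chiral ligand, which lets one allyl face cyclise faster (Curtin–Hammett control), so the two face-isomeric complexes that arise from the two carbonate enantiomers must interconvert before closure. A π–σ–π shift through C2′ would turn the dienyl arm anti, so this exchange has to come from anti displacement of palladium by a second Pd(0), which is why a high palladium loading, chloride-free conditions and acetic acid (to hold back the phenoxide and slow the closure) are chosen. The single E geometry of the ionising alkene, carried unchanged from 3, gives the ligand one allyl geometry to read, which matters because E and Z allyl termini are expected to answer the same ligand with opposite senses.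

Step 11
Reactants: 16 methyl (2R)-2-methyl-2-[(1E,3E)-4-methyl-6-(2,6,6-trimethylcyclohex-1-en-1-yl)hexa-1,3-dien-1-yl]chromane-6-carboxylate
Product: 17 (2R)-2-methyl-2-[(1E,3E)-4-methyl-6-(2,6,6-trimethylcyclohex-1-en-1-yl)hexa-1,3-dien-1-yl]chromane-6-carboxylic acid (target)
Conditions: LiOH·H2O (5 equiv), THF/MeOH/H2O (3:1:1), 40 °C; AcOH to pH 5, 0 °C
Reagents that add atoms: lithium hydroxide, [Li+].[OH-]
Why: Saponification of the methyl benzoate leaves the base-stable tertiary dienylic aryl ether untouched, and the mild acetic acid work-up avoids acid ionisation at C2, so the stereocentre and the diene geometry should be preserved.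

**Compound list**

1 | methyl 4-hydroxy-3-iodobenzoate | COC(=O)c1ccc(O)c(I)c1 | starting material
2 | methyl 4-[(tert-butyldimethylsilyl)oxy]-3-iodobenzoate | COC(=O)c1ccc(O[Si](C)(C)C(C)(C)C)c(I)c1 | intermediate
3 | (2E)-3-methylpent-2-en-4-yn-1-ol | OC/C=C(C)/C#C | starting material
4 | methyl 4-[(tert-butyldimethylsilyl)oxy]-3-[(3E)-5-hydroxy-3-methylpent-3-en-1-yn-1-yl]benzoate | COC(=O)c1ccc(O[Si](C)(C)C(C)(C)C)c(C#C/C(C)=C/CO)c1 | intermediate
5 | methyl 4-[(tert-butyldimethylsilyl)oxy]-3-[(1Z,3E)-5-hydroxy-3-methylpenta-1,3-dien-1-yl]benzoate | COC(=O)c1ccc(O[Si](C)(C)C(C)(C)C)c(/C=C\C(C)=C\CO)c1 | intermediate (not isolated)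
6 | methyl 4-[(tert-butyldimethylsilyl)oxy]-3-[(3E)-5-hydroxy-3-methylpent-3-en-1-yl]benzoate | COC(=O)c1ccc(O[Si](C)(C)C(C)(C)C)c(CC/C(C)=C/CO)c1 | intermediate
7 | methyl 4-[(tert-butyldimethylsilyl)oxy]-3-[(3E)-3-methyl-5-oxopent-3-en-1-yl]benzoate | COC(=O)c1ccc(O[Si](C)(C)C(C)(C)C)c(CC/C(C)=C/C=O)c1 | intermediate
8 | dihydro-β-ionone, 4-(2,6,6-trimethylcyclohex-1-en-1-yl)butan-2-one | CC(=O)CCC1=C(C)CCCC1(C)C | starting material
9 | diethyl 4-(2,6,6-trimethylcyclohex-1-en-1-yl)but-1-en-2-yl phosphate | C=C(CCC1=C(C)CCCC1(C)C)OP(=O)(OCC)OCC | intermediate (not isolated)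
10 | 2-(but-3-yn-1-yl)-1,3,3-trimethylcyclohex-1-ene | C#CCCC1=C(C)CCCC1(C)C | intermediate
11 | dimethyl[(1E)-2-methyl-4-(2,6,6-trimethylcyclohex-1-en-1-yl)but-1-en-1-yl]alane | C[Al](C)/C=C(\C)CCC1=C(C)CCCC1(C)C | intermediate (not isolated)
12 | 2-[(3E)-4-iodo-3-methylbut-3-en-1-yl]-1,3,3-trimethylcyclohex-1-ene | I/C=C(\C)CCC1=C(C)CCCC1(C)C | intermediate
13 | methyl 4-[(tert-butyldimethylsilyl)oxy]-3-[(3E,6E)-5-hydroxy-3,7-dimethyl-9-(2,6,6-trimethylcyclohex-1-en-1-yl)nona-3,6-dien-1-yl]benzoate, racemic | COC(=O)c1ccc(O[Si](C)(C)C(C)(C)C)c(CC/C(C)=C/C(O)/C=C(\C)CCC2=C(C)CCCC2(C)C)c1 | intermediate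
14 | methyl 4-[(tert-butyldimethylsilyl)oxy]-3-[(3E,6E)-5-[(methoxycarbonyl)oxy]-3,7-dimethyl-9-(2,6,6-trimethylcyclohex-1-en-1-yl)nona-3,6-dien-1-yl]benzoate, racemic | COC(=O)OC(/C=C(C)/CCc1cc(C(=O)OC)ccc1O[Si](C)(C)C(C)(C)C)/C=C(\C)CCC1=C(C)CCCC1(C)C | intermediate
15 | methyl 4-hydroxy-3-[(3E,6E)-5-[(methoxycarbonyl)oxy]-3,7-dimethyl-9-(2,6,6-trimethylcyclohex-1-en-1-yl)nona-3,6-dien-1-yl]benzoate, racemic | COC(=O)OC(/C=C(C)/CCc1cc(C(=O)OC)ccc1O)/C=C(\C)CCC1=C(C)CCCC1(C)C | intermediate
16 | methyl (2R)-2-methyl-2-[(1E,3E)-4-methyl-6-(2,6,6-trimethylcyclohex-1-en-1-yl)hexa-1,3-dien-1-yl]chromane-6-carboxylate | CC1=C(CC/C(C)=C/C=C/[C@@]2(C)CCc3cc(C(=O)OC)ccc3O2)C(C)(C)CCC1 | intermediate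
17 | (2R)-2-methyl-2-[(1E,3E)-4-methyl-6-(2,6,6-trimethylcyclohex-1-en-1-yl)hexa-1,3-dien-1-yl]chromane-6-carboxylic acid | CC1=C(CC/C(C)=C/C=C/[C@@]2(C)CCc3cc(C(=O)O)ccc3O2)C(C)(C)CCC1 | target

**Step count and risks**

Total steps: 11. Longest linear sequence: 9 (steps 1, 2, 3, 4, 7, 8, 9, 10, 11); the ionone branch (steps 5, 6) joins at step 7.

Steps most likely to fail:

1. Step 10. The two face-isomeric allyl-palladium complexes may not interconvert before ring closure. Each carbonate enantiomer would then be carried through with its own stereochemical memory and the enantiomeric excess would collapse toward a kinetic resolution. Loss of a proton from the cation to a tetraene, or re-ionisation of the product ether, could add to this. The fallback uses known chemistry, sets out from 6 and comes back at 16. Alcohol 6 is acylated (ClCO2Me, pyridine, CH2Cl2, 0 °C) to the primary allylic carbonate methyl 4-[(tert-butyldimethylsilyl)oxy]-3-[(3E)-5-[(methoxycarbonyl)oxy]-3-methylpent-3-en-1-yl]benzoate F1. Buffered TBAF then frees the phenol to give methyl 4-hydroxy-3-[(3E)-5-[(methoxycarbonyl)oxy]-3-methylpent-3-en-1-yl]benzoate F2. The established Pd/Trost-ligand cyclisation of this class of primary carbonate (AcOH, CH2Cl2), in which the allyl faces exchange through the unsubstituted terminus, should give methyl (2R)-2-ethenyl-2-methylchromane-6-carboxylate F3. Ozonolysis (O3, CH2Cl2/MeOH, −78 °C; Me2S) should give methyl (2R)-2-formyl-2-methylchromane-6-carboxylate F4. Takai olefination (CrCl2, CHI3, THF) should give methyl (2R)-2-[(E)-2-iodoethenyl]-2-methylchromane-6-carboxylate F5. Negishi coupling of F5 with alkenylalane 11 (made from 10 as in step 6; Pd(PPh3)4, ZnCl2, THF) then builds the (1′E,3′E)-diene and gives 16.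

2. Step 3. Diimide may stall at the styrene stage or, in the excess needed, begin to saturate the trisubstituted alkene, so that chemoselectivity between the two alkenes is lost. The fallback sets out from 2 and 3 and comes back at 6, replacing alkynylation and reduction by a C(sp3)–C(sp2) coupling. Lindlar semi-hydrogenation of 3 gives (2E)-3-methylpenta-2,4-dien-1-ol F6. 9-BBN (2.1 equiv, THF) adds to the terminal vinyl group to give the O-borylated B-alkyl-9-BBN adduct 9-[(3E)-5-(9-borabicyclo[3.3.1]nonan-9-yloxy)-3-methylpent-3-en-1-yl]-9-borabicyclo[3.3.1]nonane F7. B-alkyl Suzuki–Miyaura coupling of F7 with 2 (PdCl2(dppf), anhydrous K3PO4, DMF, 50 °C; aqueous work-up) should deliver 6.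

3. Step 9. Once the phenol is unmasked beside the ionisable bis-allylic carbonate, any phenoxide formed could close the ring without the catalyst (giving racemic material) or the carbonate could be lost by solvolysis. The fallback sets out from 13 and comes back at 15, unmasking the phenol before the leaving group is installed. Silyl ether 13 is cleaved (TBAF, THF, 0 °C) to methyl 4-hydroxy-3-[(3E,6E)-5-hydroxy-3,7-dimethyl-9-(2,6,6-trimethylcyclohex-1-en-1-yl)nona-3,6-dien-1-yl]benzoate F8. Both hydroxyls are acylated (ClCO2Me, pyridine, CH2Cl2, 0 °C) to methyl 4-[(methoxycarbonyl)oxy]-3-[(3E,6E)-5-[(methoxycarbonyl)oxy]-3,7-dimethyl-9-(2,6,6-trimethylcyclohex-1-en-1-yl)nona-3,6-dien-1-yl]benzoate F9. The far more electrophilic aryl carbonate is then removed by aminolysis with one equivalent of pyrrolidine (THF, 0 °C), which should give 15 without fluoride or excess base.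

**Further compounds**

F1 | step 10 | methyl 4-[(tert-butyldimethylsilyl)oxy]-3-[(3E)-5-[(methoxycarbonyl)oxy]-3-methylpent-3-en-1-yl]benzoate | COC(=O)OC/C=C(C)/CCc1cc(C(=O)OC)ccc1O[Si](C)(C)C(C)(C)C
F2 | step 10 | methyl 4-hydroxy-3-[(3E)-5-[(methoxycarbonyl)oxy]-3-methylpent-3-en-1-yl]benzoate | COC(=O)OC/C=C(C)/CCc1cc(C(=O)OC)ccc1O
F3 | step 10 | methyl (2R)-2-ethenyl-2-methylchromane-6-carboxylate | C=C[C@@]1(C)CCc2cc(C(=O)OC)ccc2O1
F4 | step 10 | methyl (2R)-2-formyl-2-methylchromane-6-carboxylate | O=C[C@@]1(C)CCc2cc(C(=O)OC)ccc2O1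
F5 | step 10 | methyl (2R)-2-[(E)-2-iodoethenyl]-2-methylchromane-6-carboxylate | I/C=C/[C@@]1(C)CCc2cc(C(=O)OC)ccc2O1
F6 | step 3 | (2E)-3-methylpenta-2,4-dien-1-ol | OC/C=C(C)/C=C
F7 | step 3 | 9-[(3E)-5-(9-borabicyclo[3.3.1]nonan-9-yloxy)-3-methylpent-3-en-1-yl]-9-borabicyclo[3.3.1]nonane | C(/C=C(C)/CCB1C2CCCC1CCC2)OB1C2CCCC1CCC2
F8 | step 9 | methyl 4-hydroxy-3-[(3E,6E)-5-hydroxy-3,7-dimethyl-9-(2,6,6-trimethylcyclohex-1-en-1-yl)nona-3,6-dien-1-yl]benzoate, racemic | COC(=O)c1ccc(O)c(CC/C(C)=C/C(O)/C=C(\C)CCC2=C(C)CCCC2(C)C)c1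
F9 | step 9 | methyl 4-[(methoxycarbonyl)oxy]-3-[(3E,6E)-5-[(methoxycarbonyl)oxy]-3,7-dimethyl-9-(2,6,6-trimethylcyclohex-1-en-1-yl)nona-3,6-dien-1-yl]benzoate, racemic | COC(=O)OC(/C=C(C)/CCc1cc(C(=O)OC)ccc1OC(=O)OC)/C=C(\C)CCC1=C(C)CCCC1(C)C
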